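## Retrosynthetic overview

- The last step is global hydrogenolysis of the tetradeca-O-benzyl pentamer. The last skeletal bond is the ring B–O–ring C ether, made by copper-catalysed coupling of phenol fragment AB with aryl bromide fragment CDE.
- Fragments AB and CD both come from one new reaction: insertion of 3,4,5-tris(benzyloxy)benzyne into the O–B bond of an aryl pinacol borate (ring A phenol or ring C bromophenol), followed by C–B to C–OH oxidation. This forms the A–O–B (or C–O–D) ether and places the neighbouring oxygen of ring B (or ring D) in one regiodefined operation.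
- Ring E is attached to fragment CD by Chan–Lam coupling with the ring E boronic acid; the ring C bromide survives for the final coupling.
- No ring is built: all five benzene rings are bought (phloroglucinol, gallaldehyde, 2,6-dihydroxybenzaldehyde and 5-bromopyrogallol derivatives). Order of ether formation: A–B and C–D (aryne), D–E (Chan–Lam), B–C (Ullmann).

Assumption: the target has no stereocentre and no hindered axis, so it is achiral and "single enantiomer" means the one constitution given; no stereochemistry has to be set.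

## Route

Step 1
Reactants: 1 1,3,5-tris(benzyloxy)benzene
Product: 3 2,4,6-tris(benzyloxy)benzaldehyde, via iminium chloride 2 (not isolated)
Conditions: POCl3 (1.2 equiv), DMF, 0 °C to rt; then ice-water
Reagents that add atoms: N,N-dimethylformamide, CN(C)C=O; water, O
Why: Vilsmeier–Haack formylation; the three equivalent ring positions are each activated by three alkoxy groups, and the iminium ion deactivates the ring against a second formylation.

Step 2
Reactants: 3 2,4,6-tris(benzyloxy)benzaldehyde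
Product: 5 2,4,6-tris(benzyloxy)phenol, via aryl formate 4 (not isolated)
Conditions: mCPBA (1.3 equiv), CH2Cl2, 0 °C to rt; then K2CO3 (cat.), MeOH, rt
Reagents that add atoms: 3-chloroperoxybenzoic acid, O=C(OO)c1cccc(Cl)c1
Why: Baeyer–Villiger (Dakin-type) oxidation, in which the electron-rich aryl group migrates in preference to hydride, followed by methanolysis of the formate.

Step 3
Reactants: 6 3,4,5-trihydroxybenzaldehyde
Product: 7 3,4,5-tris(benzyloxy)benzaldehyde
Conditions: BnBr (3.5 equiv), K2CO3, DMF, 60 °C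
Reagents that add atoms: benzyl bromide, BrCc1ccccc1
Why: Williamson ether synthesis on three phenoxides; the aldehyde is inert to carbonate.

Step 4
Reactants: 7 3,4,5-tris(benzyloxy)benzaldehyde
Product: 9 3,4,5-tris(benzyloxy)phenol, via aryl formate 8 (not isolated)
Conditions: mCPBA (1.3 equiv), CH2Cl2, 0 °C to rt; then K2CO3 (cat.), MeOH, rt
Reagents that add atoms: 3-chloroperoxybenzoic acid, O=C(OO)c1cccc(Cl)c1
Why: Baeyer–Villiger (Dakin-type) oxidation with aryl migration favoured by the para alkoxy group, then formate methanolysis.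

Step 5
Reactants: 9 3,4,5-tris(benzyloxy)phenol
Product: 10 2-bromo-3,4,5-tris(benzyloxy)phenol
Conditions: NBS (1.0 equiv), CH2Cl2, −78 °C to 0 °C
Reagents that add atoms: N-bromosuccinimide, O=C1CCC(=O)N1Br
Why: Electrophilic aromatic bromination ortho to the free hydroxyl (para is blocked, the two ortho positions are equivalent), held at the mono-bromide by stoichiometry and low temperature.

Step 6
Reactants: 10 2-bromo-3,4,5-tris(benzyloxy)phenol
Product: 13 3,4,5-tris(benzyloxy)-2-(trimethylsilyl)phenyl trifluoromethanesulfonate, via aryl trimethylsilyl ether 11 (not isolated), via lithium 2-silylphenolate 12 (not isolated)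
Conditions: HMDS, THF, reflux, then evaporate; n-BuLi (1.1 equiv), THF, −78 °C; then Tf2O (1.2 equiv), −78 °C to 0 °C
Reagents that add atoms: hexamethyldisilazane, C[Si](C)(C)N[Si](C)(C)C; trifluoromethanesulfonic anhydride, O=S(=O)(OS(=O)(=O)C(F)(F)F)C(F)(F)F
Why: O-silylation, bromine–lithium exchange and anionic O-to-C silyl migration (retro-Brook rearrangement), then triflation of the lithium phenolate; this is the standard entry to 2-silylaryl triflate aryne precursors, and the exchange at −78 °C is faster than benzylic deprotonation.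

Step 7
Reactants: 5 2,4,6-tris(benzyloxy)phenol; 13 3,4,5-tris(benzyloxy)-2-(trimethylsilyl)phenyl trifluoromethanesulfonate
Product: 16 2,3,4-tris(benzyloxy)-6-[2,4,6-tris(benzyloxy)phenoxy]phenol (fragment AB), via aryl pinacol borate 14 (not isolated), via arylboronic ester 15 (not isolated)
Conditions: 5 (2.5 equiv), HBpin (2.5 equiv), toluene, 60 °C, then evaporate; 13 (1.0 equiv), KF (3 equiv), 18-crown-6 (3 equiv), THF, 0 °C to rt; then 30% H2O2, aq NaHCO3, THF, 0 °C
Reagents that add atoms: hydrogen peroxide, OO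
Why: Proposed new method: formal insertion of an aryne into the O–B bond of an aryl pinacol borate (aryne aryloxyboration) — fluoride desilylates 13 to 3,4,5-tris(benzyloxy)benzyne and opens 14 to a fluoroborate that releases the hindered aryloxide; the aryloxide adds to the aryne carbon remote from the flanking benzyloxy group (the regiochemistry general for 3-alkoxyarynes, since the carbanion then sits next to the inductively stabilising C–O bond), and in the aprotic medium the aryl anion is captured at boron by F–Bpin or by excess 14 before it is protonated, giving 15, whose C–B bond is oxidised to C–OH in place; the closest known reaction types are the fluoride-induced O-arylation of phenols with arynes from 2-silylaryl triflates, aryne σ-insertions into element–heteroatom bonds such as Sn–S and Si–N, and the borylation of aryl anions with borate esters; the step makes the ring A–O–ring B ether and puts the next oxygen on a ring carbon that electrophilic substitution could not single out.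

Step 8
Reactants: 17 2,6-dihydroxybenzaldehyde
Product: 18 2,6-bis(benzyloxy)benzaldehyde
Conditions: BnBr (2.4 equiv), K2CO3, DMF, 70 °C
Reagents that add atoms: benzyl bromide, BrCc1ccccc1
Why: Williamson ether synthesis; heating overcomes the hydrogen bond of the ortho hydroxyls to the aldehyde.

Step 9
Reactants: 18 2,6-bis(benzyloxy)benzaldehyde
Product: 20 2,6-bis(benzyloxy)phenol, via aryl formate 19 (not isolated)
Conditions: mCPBA (1.3 equiv), CH2Cl2, 0 °C to rt; then K2CO3 (cat.), MeOH, rt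
Reagents that add atoms: 3-chloroperoxybenzoic acid, O=C(OO)c1cccc(Cl)c1
Why: Baeyer–Villiger (Dakin-type) oxidation with migration of the di-ortho-alkoxy aryl group, then formate methanolysis.

Step 10
Reactants: 20 2,6-bis(benzyloxy)phenol
Product: 21 2,6-bis(benzyloxy)-4-bromophenol
Conditions: NBS (1.0 equiv), CHCl3, −45 °C to rt
Reagents that add atoms: N-bromosuccinimide, O=C1CCC(=O)N1Br
Why: Electrophilic aromatic bromination para to the free hydroxyl, the strongest director, with both ortho positions blocked (the same selectivity as in the bromination of 2,6-dimethoxyphenol).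

Step 11
Reactants: 21 2,6-bis(benzyloxy)-4-bromophenol; 13 3,4,5-tris(benzyloxy)-2-(trimethylsilyl)phenyl trifluoromethanesulfonate
Product: 24 2,3,4-tris(benzyloxy)-6-[2,6-bis(benzyloxy)-4-bromophenoxy]phenol (fragment CD), via aryl pinacol borate 22 (not isolated), via arylboronic ester 23 (not isolated)
Conditions: 21 (2.5 equiv), HBpin (2.5 equiv), toluene, 60 °C, then evaporate; 13 (1.0 equiv), KF (3 equiv), 18-crown-6 (3 equiv), THF, 0 °C to rt; then 30% H2O2, aq NaHCO3, THF, 0 °C
Reagents that add atoms: hydrogen peroxide, OO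
Why: Proposed new method: second use of the aryne O–B insertion of step 7 — fluoride generates the aryne and frees the aryloxide from 22, the aryloxide adds at the aryne carbon remote from the flanking benzyloxy group, the ortho aryl anion is trapped at boron to give 23, and oxidation turns C–B into C–OH; the closest known reaction types are the aryne O-arylation of phenols and aryne σ-bond insertions, and the aryl bromide is inert to fluoride and to the buffered peroxide.

Step 12
Reactants: 25 5-bromo-1,2,3-trimethoxybenzene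
Product: 26 5-bromobenzene-1,2,3-triol
Conditions: BBr3 (3.5 equiv), CH2Cl2, −78 °C to rt; then H2O
Reagents that add atoms: none
Why: Lewis-acid cleavage of aryl methyl ethers by BBr3 (bromide attacks the methyl of the O–B adduct); the aryl bromide is untouched.

Step 13
Reactants: 26 5-bromobenzene-1,2,3-triol
Product: 27 5-bromo-1,2,3-tris(benzyloxy)benzene
Conditions: BnBr (3.5 equiv), K2CO3, degassed DMF, 60 °C, Ar
Reagents that add atoms: benzyl bromide, BrCc1ccccc1
Why: Williamson ether synthesis, run under argon because the pyrogallol trianion is air-sensitive.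

Step 14
Reactants: 27 5-bromo-1,2,3-tris(benzyloxy)benzene
Product: 30 [3,4,5-tris(benzyloxy)phenyl]boronic acid, via aryllithium 28 (not isolated), via lithium triisopropoxyborate 29 (not isolated)
Conditions: n-BuLi (1.1 equiv), THF, −78 °C; B(OiPr)3 (1.5 equiv), −78 °C to rt; then 1 M HCl
Reagents that add atoms: triisopropyl borate, CC(C)OB(OC(C)C)OC(C)C; water, O
Why: Bromine–lithium exchange, borylation of the aryllithium and hydrolysis of the ate complex, a standard boronic acid synthesis.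

Step 15
Reactants: 24 2,3,4-tris(benzyloxy)-6-[2,6-bis(benzyloxy)-4-bromophenoxy]phenol; 30 [3,4,5-tris(benzyloxy)phenyl]boronic acid
Product: 31 1,2,3-tris(benzyloxy)-5-[2,6-bis(benzyloxy)-4-bromophenoxy]-4-[3,4,5-tris(benzyloxy)phenoxy]benzene (fragment CDE)
Conditions: 30 (2.5 equiv), Cu(OAc)2 (1.0 equiv), pyridine (5 equiv), 4 Å MS, CH2Cl2, O2 (1 atm), rt, 48 h
Reagents that add atoms: none
Why: Chan–Lam oxidative C–O coupling with O2 as terminal oxidant, which returns copper to the divalent state; di-ortho-substituted phenols are competent partners, the aryl bromide is inert at room temperature, and phenol homocoupling is blocked because both ortho positions and the para position carry oxygen.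

Step 16
Reactants: 16 2,3,4-tris(benzyloxy)-6-[2,4,6-tris(benzyloxy)phenoxy]phenol; 31 1,2,3-tris(benzyloxy)-5-[2,6-bis(benzyloxy)-4-bromophenoxy]-4-[3,4,5-tris(benzyloxy)phenoxy]benzene
Product: 32 1,2,3-tris(benzyloxy)-4-{3,5-bis(benzyloxy)-4-[3,4,5-tris(benzyloxy)-2-(3,4,5-tris(benzyloxy)phenoxy)phenoxy]phenoxy}-5-[2,4,6-tris(benzyloxy)phenoxy]benzene (tetradeca-O-benzyl ether of the target)
Conditions: 16 (1.2 equiv), CuI (20 mol%), picolinic acid (40 mol%), K3PO4 (2 equiv), DMSO/toluene 3:1, 100 °C, Ar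
Reagents that add atoms: none
Why: Ullmann-type copper-catalysed diaryl ether synthesis with the picolinic acid ligand system, which tolerates di-ortho-substituted phenols and electron-rich aryl bromides; the bromide carbon of 31 is flanked only by hydrogens, and each partner has a single reactive site.

Step 17
Reactants: 32 tetradeca-O-benzyl ether of the target
Product: 33 4-{3,5-dihydroxy-4-[3,4,5-trihydroxy-2-(3,4,5-trihydroxyphenoxy)phenoxy]phenoxy}-5-(2,4,6-trihydroxyphenoxy)benzene-1,2,3-triol (CNP0273977.0)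
Conditions: H2 (1 atm), Pd/C (10%), degassed THF/MeOH 1:1, rt; filter and concentrate under Ar
Reagents that add atoms: none
Why: Catalytic hydrogenolysis of the fourteen benzyl aryl ethers; diaryl ether bonds and the arene rings are inert, and the reducing medium protects the air-sensitive polyphenol.

## Compound list

1 | 1,3,5-tris(benzyloxy)benzene | c1(OCc2ccccc2)cc(OCc2ccccc2)cc(OCc2ccccc2)c1 | starting material
2 | N-[2,4,6-tris(benzyloxy)benzylidene]-N-methylmethanaminium chloride | C[N+](C)=Cc1c(OCc2ccccc2)cc(OCc2ccccc2)cc1OCc1ccccc1.[Cl-] | intermediate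
3 | 2,4,6-tris(benzyloxy)benzaldehyde | O=Cc1c(OCc2ccccc2)cc(OCc2ccccc2)cc1OCc1ccccc1 | intermediate
4 | 2,4,6-tris(benzyloxy)phenyl formate | O=COc1c(OCc2ccccc2)cc(OCc2ccccc2)cc1OCc1ccccc1 | intermediate
5 | 2,4,6-tris(benzyloxy)phenol | Oc1c(OCc2ccccc2)cc(OCc2ccccc2)cc1OCc1ccccc1 | intermediate
6 | 3,4,5-trihydroxybenzaldehyde | O=Cc1cc(O)c(O)c(O)c1 | starting material
7 | 3,4,5-tris(benzyloxy)benzaldehyde | O=Cc1cc(OCc2ccccc2)c(OCc2ccccc2)c(OCc2ccccc2)c1 | intermediate
8 | 3,4,5-tris(benzyloxy)phenyl formate | O=COc1cc(OCc2ccccc2)c(OCc2ccccc2)c(OCc2ccccc2)c1 | intermediate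
9 | 3,4,5-tris(benzyloxy)phenol | Oc1cc(OCc2ccccc2)c(OCc2ccccc2)c(OCc2ccccc2)c1 | intermediate
10 | 2-bromo-3,4,5-tris(benzyloxy)phenol | Oc1cc(OCc2ccccc2)c(OCc2ccccc2)c(OCc2ccccc2)c1Br | intermediate
11 | [2-bromo-3,4,5-tris(benzyloxy)phenoxy]trimethylsilane | C[Si](C)(C)Oc1cc(OCc2ccccc2)c(OCc2ccccc2)c(OCc2ccccc2)c1Br | intermediate
12 | lithium 3,4,5-tris(benzyloxy)-2-(trimethylsilyl)phenolate | [Li+].[O-]c1cc(OCc2ccccc2)c(OCc2ccccc2)c(OCc2ccccc2)c1[Si](C)(C)C | intermediate
13 | 3,4,5-tris(benzyloxy)-2-(trimethylsilyl)phenyl trifluoromethanesulfonate | C[Si](C)(C)c1c(OS(=O)(=O)C(F)(F)F)cc(OCc2ccccc2)c(OCc2ccccc2)c1OCc1ccccc1 | intermediate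
14 | 2-[2,4,6-tris(benzyloxy)phenoxy]-4,4,5,5-tetramethyl-1,3,2-dioxaborolane | CC1(C)OB(Oc2c(OCc3ccccc3)cc(OCc3ccccc3)cc2OCc2ccccc2)OC1(C)C | intermediate
15 | 2-{2,3,4-tris(benzyloxy)-6-[2,4,6-tris(benzyloxy)phenoxy]phenyl}-4,4,5,5-tetramethyl-1,3,2-dioxaborolane | CC1(C)OB(OC1(C)C)c1c(OCc2ccccc2)c(OCc2ccccc2)c(OCc2ccccc2)cc1Oc1c(OCc2ccccc2)cc(OCc2ccccc2)cc1OCc1ccccc1 | intermediate
16 | 2,3,4-tris(benzyloxy)-6-[2,4,6-tris(benzyloxy)phenoxy]phenol (fragment AB) | Oc1c(OCc2ccccc2)c(OCc2ccccc2)c(OCc2ccccc2)cc1Oc1c(OCc2ccccc2)cc(OCc2ccccc2)cc1OCc1ccccc1 | intermediate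
17 | 2,6-dihydroxybenzaldehyde | O=Cc1c(O)cccc1O | starting material
18 | 2,6-bis(benzyloxy)benzaldehyde | O=Cc1c(OCc2ccccc2)cccc1OCc1ccccc1 | intermediate
19 | 2,6-bis(benzyloxy)phenyl formate | O=COc1c(OCc2ccccc2)cccc1OCc1ccccc1 | intermediate
20 | 2,6-bis(benzyloxy)phenol | Oc1c(OCc2ccccc2)cccc1OCc1ccccc1 | intermediate
21 | 2,6-bis(benzyloxy)-4-bromophenol | Oc1c(OCc2ccccc2)cc(Br)cc1OCc1ccccc1 | intermediate
22 | 2-[2,6-bis(benzyloxy)-4-bromophenoxy]-4,4,5,5-tetramethyl-1,3,2-dioxaborolane | CC1(C)OB(Oc2c(OCc3ccccc3)cc(Br)cc2OCc2ccccc2)OC1(C)C | intermediate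
23 | 2-{2,3,4-tris(benzyloxy)-6-[2,6-bis(benzyloxy)-4-bromophenoxy]phenyl}-4,4,5,5-tetramethyl-1,3,2-dioxaborolane | CC1(C)OB(OC1(C)C)c1c(OCc2ccccc2)c(OCc2ccccc2)c(OCc2ccccc2)cc1Oc1c(OCc2ccccc2)cc(Br)cc1OCc1ccccc1 | intermediate
24 | 2,3,4-tris(benzyloxy)-6-[2,6-bis(benzyloxy)-4-bromophenoxy]phenol (fragment CD) | Oc1c(OCc2ccccc2)c(OCc2ccccc2)c(OCc2ccccc2)cc1Oc1c(OCc2ccccc2)cc(Br)cc1OCc1ccccc1 | intermediate
25 | 5-bromo-1,2,3-trimethoxybenzene | COc1cc(Br)cc(OC)c1OC | starting material
26 | 5-bromobenzene-1,2,3-triol | Oc1cc(Br)cc(O)c1O | intermediate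
27 | 5-bromo-1,2,3-tris(benzyloxy)benzene | Brc1cc(OCc2ccccc2)c(OCc2ccccc2)c(OCc2ccccc2)c1 | intermediate
28 | [3,4,5-tris(benzyloxy)phenyl]lithium | [Li]c1cc(OCc2ccccc2)c(OCc2ccccc2)c(OCc2ccccc2)c1 | intermediate
29 | lithium triisopropoxy[3,4,5-tris(benzyloxy)phenyl]borate | [Li+].CC(C)O[B-](OC(C)C)(OC(C)C)c1cc(OCc2ccccc2)c(OCc2ccccc2)c(OCc2ccccc2)c1 | intermediate
30 | [3,4,5-tris(benzyloxy)phenyl]boronic acid | OB(O)c1cc(OCc2ccccc2)c(OCc2ccccc2)c(OCc2ccccc2)c1 | intermediate
31 | 1,2,3-tris(benzyloxy)-5-[2,6-bis(benzyloxy)-4-bromophenoxy]-4-[3,4,5-tris(benzyloxy)phenoxy]benzene (fragment CDE) | Brc1cc(OCc2ccccc2)c(Oc2cc(OCc3ccccc3)c(OCc3ccccc3)c(OCc3ccccc3)c2Oc2cc(OCc3ccccc3)c(OCc3ccccc3)c(OCc3ccccc3)c2)c(OCc2ccccc2)c1 | intermediate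
32 | 1,2,3-tris(benzyloxy)-4-{3,5-bis(benzyloxy)-4-[3,4,5-tris(benzyloxy)-2-(3,4,5-tris(benzyloxy)phenoxy)phenoxy]phenoxy}-5-[2,4,6-tris(benzyloxy)phenoxy]benzene | c1ccccc1COc1cc(OCc2ccccc2)c(Oc2cc(OCc3ccccc3)c(OCc3ccccc3)c(OCc3ccccc3)c2Oc2cc(OCc3ccccc3)c(Oc3cc(OCc4ccccc4)c(OCc4ccccc4)c(OCc4ccccc4)c3Oc3cc(OCc4ccccc4)c(OCc4ccccc4)c(OCc4ccccc4)c3)c(OCc3ccccc3)c2)c(OCc2ccccc2)c1 | intermediate
33 | 4-{3,5-dihydroxy-4-[3,4,5-trihydroxy-2-(3,4,5-trihydroxyphenoxy)phenoxy]phenoxy}-5-(2,4,6-trihydroxyphenoxy)benzene-1,2,3-triol (CNP0273977.0) | Oc1cc(O)c(Oc2cc(O)c(O)c(O)c2Oc2cc(O)c(Oc3cc(O)c(O)c(O)c3Oc3cc(O)c(O)c(O)c3)c(O)c2)c(O)c1 | target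

## Step count and risk

Total step count: 17.
Longest linear sequence: 8 steps (steps 3, 4, 5, 6, 11, 15, 16, 17).

The three steps most likely to fail:

**Step 7 (the new aryne O–B insertion, first use).** The aryl anion may be protonated, may deprotonate the neighbouring benzyl CH2, or fluoride may be held too tightly by boron. The fallback uses known chemistry, sets out from 5 and comes back at 16. Commercial 2,3,4-trihydroxybenzaldehyde F1 is benzylated (BnBr, K2CO3, DMF) to 2,3,4-tris(benzyloxy)benzaldehyde F2. Baeyer–Villiger oxidation with mCPBA gives 2,3,4-tris(benzyloxy)phenyl formate F3, which is methanolysed to 2,3,4-tris(benzyloxy)phenol F4. Ortho-selective bromination (NBS, cat. iPr2NH, CH2Cl2) gives 6-bromo-2,3,4-tris(benzyloxy)phenol F5, and MOMCl/iPr2NEt gives 1-bromo-3,4,5-tris(benzyloxy)-2-(methoxymethoxy)benzene F6. Ullmann coupling of 5 with F6 (CuI, picolinic acid, K3PO4, DMSO, 90 °C, Ar) gives 1,2,3-tris(benzyloxy)-4-(methoxymethoxy)-5-[2,4,6-tris(benzyloxy)phenoxy]benzene F7. HCl in MeOH/THF removes the methoxymethyl group and delivers 16. Here the oxygen pattern of ring B is bought with the starting material instead of being created by the insertion.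

**Step 11 (the new aryne O–B insertion, second use).** The risks are those of step 7, plus possible bromine–metal exchange at the ring C bromide. The fallback uses known chemistry, sets out from 21 and comes back at 24. Bromide F6, made as in the fallback for step 7, is converted by Miyaura borylation (B2pin2, Pd(dppf)Cl2, KOAc, dioxane, 80 °C) into 2-[3,4,5-tris(benzyloxy)-2-(methoxymethoxy)phenyl]-4,4,5,5-tetramethyl-1,3,2-dioxaborolane F8. Chan–Lam coupling of F8 with 21 (Cu(OAc)2, pyridine, B(OH)3, 4 Å MS, MeCN, O2, 60 °C) leaves the aryl bromide of ring C alone and gives 1,2,3-tris(benzyloxy)-5-[2,6-bis(benzyloxy)-4-bromophenoxy]-4-(methoxymethoxy)benzene F9. HCl in MeOH/THF then gives 24. An Ullmann coupling is avoided here because 21 carries its own bromide.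

**Step 16 (final Ullmann coupling of two large fragments).** The phenol of 16 sits between a benzyloxy group and a di-ortho-substituted aryloxy group, and the perbenzylated partners dissolve poorly in DMSO. The fallback sets out from 31 and comes back at 32. Miyaura borylation of 31 (B2pin2, Pd(dppf)Cl2, KOAc, dioxane, 80 °C) gives 2-{3,5-bis(benzyloxy)-4-[3,4,5-tris(benzyloxy)-2-(3,4,5-tris(benzyloxy)phenoxy)phenoxy]phenyl}-4,4,5,5-tetramethyl-1,3,2-dioxaborolane F10. Chan–Lam coupling of F10 with 16 (Cu(OAc)2, pyridine, B(OH)3, 4 Å MS, MeCN/CH2Cl2, O2, 40 °C) gives 32. This swaps the polarity of the ring C partner and uses oxidative coupling at divalent copper, which step 15 will already have tested on a phenol with the same steric environment as 16.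

## Further compounds

F1 | step 7 | 2,3,4-trihydroxybenzaldehyde | O=Cc1ccc(O)c(O)c1O
F2 | step 7 | 2,3,4-tris(benzyloxy)benzaldehyde | O=Cc1ccc(OCc2ccccc2)c(OCc2ccccc2)c1OCc1ccccc1
F3 | step 7 | 2,3,4-tris(benzyloxy)phenyl formate | O=COc1ccc(OCc2ccccc2)c(OCc2ccccc2)c1OCc1ccccc1
F4 | step 7 | 2,3,4-tris(benzyloxy)phenol | Oc1ccc(OCc2ccccc2)c(OCc2ccccc2)c1OCc1ccccc1
F5 | step 7 | 6-bromo-2,3,4-tris(benzyloxy)phenol | Oc1c(Br)cc(OCc2ccccc2)c(OCc2ccccc2)c1OCc1ccccc1
F6 | step 7 | 1-bromo-3,4,5-tris(benzyloxy)-2-(methoxymethoxy)benzene | COCOc1c(Br)cc(OCc2ccccc2)c(OCc2ccccc2)c1OCc1ccccc1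
F7 | step 7 | 1,2,3-tris(benzyloxy)-4-(methoxymethoxy)-5-[2,4,6-tris(benzyloxy)phenoxy]benzene | COCOc1c(OCc2ccccc2)c(OCc2ccccc2)c(OCc2ccccc2)cc1Oc1c(OCc2ccccc2)cc(OCc2ccccc2)cc1OCc1ccccc1
F8 | step 11 | 2-[3,4,5-tris(benzyloxy)-2-(methoxymethoxy)phenyl]-4,4,5,5-tetramethyl-1,3,2-dioxaborolane | COCOc1c(B2OC(C)(C)C(C)(C)O2)cc(OCc2ccccc2)c(OCc2ccccc2)c1OCc1ccccc1
F9 | step 11 | 1,2,3-tris(benzyloxy)-5-[2,6-bis(benzyloxy)-4-bromophenoxy]-4-(methoxymethoxy)benzene | COCOc1c(OCc2ccccc2)c(OCc2ccccc2)c(OCc2ccccc2)cc1Oc1c(OCc2ccccc2)cc(Br)cc1OCc1ccccc1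
F10 | step 16 | 2-{3,5-bis(benzyloxy)-4-[3,4,5-tris(benzyloxy)-2-(3,4,5-tris(benzyloxy)phenoxy)phenoxy]phenyl}-4,4,5,5-tetramethyl-1,3,2-dioxaborolane | CC1(C)OB(OC1(C)C)c1cc(OCc2ccccc2)c(Oc2cc(OCc3ccccc3)c(OCc3ccccc3)c(OCc3ccccc3)c2Oc2cc(OCc3ccccc3)c(OCc3ccccc3)c(OCc3ccccc3)c2)c(OCc2ccccc2)c1
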